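**Retrosynthetic overview** (quinic acid numbering: C1 = C(OH)(CO2H), C2/C6 = CH2, C3 = CH(OH), C4 = CH(O-malonyl), C5 = CH(O-caffeoyl))
- Target ⇒ fully protected diester (one acidolysis) ⇒ tert-butyl (−)-quinate by two site-selective acylations: malonyl on O4 through cis-diol recognition, then caffeoyl on the equatorial O5.
- tert-Butyl quinate ⇒ 5-oxocyclohex-3-ene-1-carboxylate (enone) by hydroxyl-directed 1,3-anti reduction (sets C5) and anti-dihydroxylation of C3=C4 (sets C3, C4); all three centres are relayed from C1.
- Enone ⇒ achiral 3-oxocyclobutane + acetylene: a desymmetrizing two-carbon ring expansion forms C2–C3 and C4–C5 and cleaves the old C2–C5 bond. The cyclohexane is the only ring formed in the route (four-membered ring in, six-membered ring out).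
- Enabling feature: C1 carries no hydrogen and sits between two CH2 groups (C2, C6), with the oxygenated C5 in a 1,3-relation to it. The path C2–C1–C6–C5 therefore folds into a 3,3-disubstituted cyclobutanone with a mirror plane through C1 and C5. C1 is stereogenic in the target only because its two ring arms differ, and ring strain drives the C5–C2 cleavage.
- Cyclobutanone ⇐ commercial 3-methylidenecyclobutanecarboxylic acid (esterification, enolate hydroxylation, silylation, ozonolysis).

Key step: step 5

Assumption: the sense of induction of the chiral carbene in step 5 cannot be predicted with certainty; the ligand enantiomer that delivers the (1S)-enone is used (its antipode would give the mirror-image series).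

**Step 1**
Reactants: 1 3-methylidenecyclobutane-1-carboxylic acid
Product: 2 tert-butyl 3-methylidenecyclobutane-1-carboxylate
Conditions: tert-butyl 2,2,2-trichloroacetimidate (2 equiv), CH2Cl2/cyclohexane, rt
Reagents that add atoms: tert-butyl 2,2,2-trichloroacetimidate, CC(C)(C)OC(=N)C(Cl)(Cl)Cl
Why: Imidate esterification (acid-promoted tert-butyl transfer to the carboxylic acid) runs without added strong acid, so the exocyclic alkene should survive; no stereocentre is formed.

**Step 2**
Reactants: 2 tert-butyl 3-methylidenecyclobutane-1-carboxylate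
Product: 3 tert-butyl 1-hydroxy-3-methylidenecyclobutane-1-carboxylate
Conditions: LiN(iPr)2 (1.1 equiv), THF, −78 °C; trans-3-phenyl-2-(phenylsulfonyl)oxaziridine (1.3 equiv), −78 °C; AcOH quench
Reagents that add atoms: trans-3-phenyl-2-(phenylsulfonyl)oxaziridine (Davis oxaziridine), O=S(=O)(c1ccccc1)N1OC1c1ccccc1
Why: Davis hydroxylation of the ester enolate should install the tertiary carbinol; the product is achiral because the ring keeps its mirror plane.

**Step 3**
Reactants: 3 tert-butyl 1-hydroxy-3-methylidenecyclobutane-1-carboxylate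
Product: 4 tert-butyl 3-methylidene-1-[(trimethylsilyl)oxy]cyclobutane-1-carboxylate
Conditions: Me3SiOTf (1.2 equiv), Et3N (1.5 equiv), CH2Cl2, 0 °C
Reagents that add atoms: trimethylsilyl trifluoromethanesulfonate, C[Si](C)(C)OS(=O)(=O)C(F)(F)F
Why: Silyl triflate silylation of the hindered tertiary alcohol; the ether later blocks retro-aldol opening of the β-oxygenated cyclobutanone and protonolysis of nickel intermediates.

**Step 4**
Reactants: 4 tert-butyl 3-methylidene-1-[(trimethylsilyl)oxy]cyclobutane-1-carboxylate
Product: 5 tert-butyl 3-oxo-1-[(trimethylsilyl)oxy]cyclobutane-1-carboxylate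
Conditions: O3, CH2Cl2, −78 °C; then PPh3, −78 °C → rt
Reagents that add atoms: ozone, [O-][O+]=O
Why: Ozonolysis with reductive work-up should unmask the ketone under neutral conditions that spare the tert-butyl ester and silyl ether; the cyclobutanone is achiral (mirror plane through the carbonyl carbon and the carbinol carbon).

**Step 5**
Reactants: 5 tert-butyl 3-oxo-1-[(trimethylsilyl)oxy]cyclobutane-1-carboxylate; 6 acetylene
Product: 7 tert-butyl (1S)-5-oxo-1-[(trimethylsilyl)oxy]cyclohex-3-ene-1-carboxylate
Conditions: Ni(cod)2 (10 mol %), 1,3-bis[2,6-bis(1-phenylethyl)phenyl]-4,5-dihydroimidazol-2-ylidene (12 mol %; all four stereocentres alike, the enantiomer that delivers (1S)-7), toluene, 50 °C; acetylene fed slowly (about 1.5 equiv over several hours)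
Reagents that add atoms: none
Why: Proposed new method: zerovalent nickel bearing the bulky chiral carbene should couple acetylene and the strained ketone by oxidative cyclization to a spiro oxanickelacyclopentene (C4–C5 bond), after which β-carbon elimination of one of the two enantiotopic CH2–C(O) ring bonds (release of four-ring strain) and C(sp2)–C(sp3) reductive elimination from the resulting seven-membered nickelacycle form the C3–C2 bond and the enone. The closest known reaction type is the nickel/phosphine-catalysed intermolecular insertion of internal alkynes into 3,3-disubstituted cyclobutanones, and nickel/carbene carbonyl–alkyne oxidative cyclizations are known to accept terminal alkynes; new here are unsubstituted acetylene and ligand-controlled choice between the two mirror-related ring bonds. The cyclohexenone is not closed by an exo or endo cyclization but by two-carbon ring expansion, the ring-closing event being the reductive elimination that contracts the seven-membered nickelacycle to the six-membered carbocycle. C1, prochiral in the substrate, becomes the only new stereocentre, and its configuration is set by the chiral carbene, which decides which CH2 group migrates from carbon to nickel. The step needs this enantiotopic-group selectivity and mono-insertion in preference to acetylene oligomerization, double insertion and β-siloxy elimination: the symmetric alkyne removes any regiochemical question, the quaternary C1 leaves the alkylnickel without β-hydrogen, the silyl ether (a poor leaving group that also blocks retro-aldol opening) and the bulky carbene favour reductive elimination, and slow acetylene feed keeps the alkyne concentration low.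

**Step 6**
Reactants: 7 tert-butyl (1S)-5-oxo-1-[(trimethylsilyl)oxy]cyclohex-3-ene-1-carboxylate
Product: 9 tert-butyl (1S,5R)-1,5-dihydroxycyclohex-3-ene-1-carboxylate, via hydroxy enone 8 (not isolated)
Conditions: citric acid (0.2 equiv), MeOH, 0 °C; evaporate below 20 °C; then Me4NBH(OAc)3 (5 equiv), MeCN/AcOH (1:1), −30 → −20 °C
Reagents that add atoms: none
Why: Mild acid methanolysis frees the tertiary alcohol, which exchanges onto boron and delivers hydride to the same face of the enone carbonyl (Evans–Saksena 1,3-anti reduction, 1,2-selective), so the new C5 hydroxyl should be trans to the C1 hydroxyl (5R); the crude β-hydroxy enone is reduced at once to avoid dehydration and aromatization.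

**Step 7**
Reactants: 9 tert-butyl (1S,5R)-1,5-dihydroxycyclohex-3-ene-1-carboxylate
Product: 10 tert-butyl (−)-quinate [tert-butyl (1S,3R,4S,5R)-1,3,4,5-tetrahydroxycyclohexane-1-carboxylate; O1, O3, O4 cis, O5 trans]
Conditions: OsO4 (2 mol %), NMO (1.3 equiv), acetone/H2O (5:1), 0 °C → rt
Reagents that add atoms: N-methylmorpholine N-oxide, C[N+]1([O-])CCOCC1; water, O
Why: Upjohn syn-dihydroxylation should occur on the ring face opposite the allylic C5 hydroxyl (Kishi model), which is also the face of the axial C1 hydroxyl, setting C3 and C4 cis to each other and trans to O5 as in (−)-quinic acid.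

**Step 8**
Reactants: 10 tert-butyl (−)-quinate; 11 mono-tert-butyl malonate (3-tert-butoxy-3-oxopropanoic acid)
Product: 13 tert-butyl 4-O-(3-tert-butoxy-3-oxopropanoyl)-(−)-quinate, via acid chloride 12 (not isolated)
Conditions: 11, 1-chloro-N,N,2-trimethylprop-1-en-1-amine (Ghosez reagent, 1.05 equiv), CH2Cl2, 0 °C; then 10, 2-aminoethyl diphenylborinate (10 mol %), iPr2NEt (1.5 equiv), MeCN, 0 °C → rt
Reagents that add atoms: none
Why: The borinate binds the only cis-1,2-diol (O3/O4) as a tetracoordinate adduct, and the acid chloride, made under neutral conditions, should acylate its equatorial oxygen O4 (borinic-acid-catalysed regioselective acylation of cis-diols); no stereocentre is touched.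

**Step 9**
Reactants: 14 caffeic acid
Product: 16 (E)-3-[3,4-bis(methoxymethoxy)phenyl]prop-2-enoic acid, via tris-MOM ester 15 (not isolated)
Conditions: MOMCl (3.5 equiv), iPr2NEt (4 equiv), CH2Cl2/DMF, 0 °C → rt; then LiOH (3 equiv), THF/MeOH/H2O, rt; 1 M HCl to pH 4
Reagents that add atoms: chloromethyl methyl ether, COCCl
Why: O-Alkylation of the carboxylate and both phenols followed by saponification, which cleaves only the acyl acetal ester because aryl MOM ethers are base-stable acetals; the E-alkene is not affected.

**Step 10**
Reactants: 13 tert-butyl 4-O-(3-tert-butoxy-3-oxopropanoyl)-(−)-quinate; 16 (E)-3-[3,4-bis(methoxymethoxy)phenyl]prop-2-enoic acid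
Product: 17 tert-butyl 5-O-{(E)-3-[3,4-bis(methoxymethoxy)phenyl]prop-2-enoyl}-4-O-(3-tert-butoxy-3-oxopropanoyl)-(−)-quinate
Conditions: 16 (1.1 equiv), DIC (1.2 equiv), DMAP (0.1 equiv), CH2Cl2, −10 → 0 °C
Reagents that add atoms: none
Why: Steglich esterification should acylate the equatorial secondary 5-OH in preference to the axial 3-OH (flanked by the new ester and 1,3-diaxial to O1) and the tertiary 1-OH; low temperature and catalytic DMAP limit acyl migration.

**Step 11**
Reactants: 17 tert-butyl 5-O-{(E)-3-[3,4-bis(methoxymethoxy)phenyl]prop-2-enoyl}-4-O-(3-tert-butoxy-3-oxopropanoyl)-(−)-quinate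
Product: 18 5-O-[(E)-caffeoyl]-4-O-malonyl-(−)-quinic acid (target)
Conditions: TFA/CH2Cl2 (1:1), H2O (5 equiv), 0 °C → rt; reversed-phase chromatography
Reagents that add atoms: none
Why: Acidolysis cleaves both tert-butyl esters (loss of isobutene) and hydrolyses both MOM acetals in one base-free operation, so the malonyl and caffeoyl esters should neither hydrolyse nor migrate and no stereocentre is affected.

**Compound list**
1 | 3-methylidenecyclobutane-1-carboxylic acid | C=C1CC(C(=O)O)C1 | starting material
2 | tert-butyl 3-methylidenecyclobutane-1-carboxylate | C=C1CC(C(=O)OC(C)(C)C)C1 | intermediate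
3 | tert-butyl 1-hydroxy-3-methylidenecyclobutane-1-carboxylate | C=C1CC(O)(C(=O)OC(C)(C)C)C1 | intermediate
4 | tert-butyl 3-methylidene-1-[(trimethylsilyl)oxy]cyclobutane-1-carboxylate | C=C1CC(O[Si](C)(C)C)(C(=O)OC(C)(C)C)C1 | intermediate
5 | tert-butyl 3-oxo-1-[(trimethylsilyl)oxy]cyclobutane-1-carboxylate | O=C1CC(O[Si](C)(C)C)(C(=O)OC(C)(C)C)C1 | intermediate
6 | acetylene | C#C | starting material
7 | tert-butyl (1S)-5-oxo-1-[(trimethylsilyl)oxy]cyclohex-3-ene-1-carboxylate | C1=CC[C@@](O[Si](C)(C)C)(C(=O)OC(C)(C)C)CC1=O | intermediate
8 | tert-butyl (1S)-1-hydroxy-5-oxocyclohex-3-ene-1-carboxylate | C1=CC[C@@](O)(C(=O)OC(C)(C)C)CC1=O | intermediate (not isolated)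
9 | tert-butyl (1S,5R)-1,5-dihydroxycyclohex-3-ene-1-carboxylate | C1=CC[C@@](O)(C(=O)OC(C)(C)C)C[C@H]1O | intermediate
10 | tert-butyl (−)-quinate | O[C@@H]1[C@H](O)C[C@@](O)(C(=O)OC(C)(C)C)C[C@H]1O | intermediate
11 | mono-tert-butyl malonate | CC(C)(C)OC(=O)CC(=O)O | starting material
12 | tert-butyl 3-chloro-3-oxopropanoate | CC(C)(C)OC(=O)CC(=O)Cl | intermediate (not isolated)
13 | tert-butyl 4-O-(3-tert-butoxy-3-oxopropanoyl)-(−)-quinate | CC(C)(C)OC(=O)CC(=O)O[C@@H]1[C@H](O)C[C@@](O)(C(=O)OC(C)(C)C)C[C@H]1O | intermediate
14 | caffeic acid | O=C(O)/C=C/c1ccc(O)c(O)c1 | starting material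
15 | methoxymethyl (E)-3-[3,4-bis(methoxymethoxy)phenyl]prop-2-enoate | COCOC(=O)/C=C/c1ccc(OCOC)c(OCOC)c1 | intermediate (not isolated)
16 | (E)-3-[3,4-bis(methoxymethoxy)phenyl]prop-2-enoic acid | O=C(O)/C=C/c1ccc(OCOC)c(OCOC)c1 | intermediate
17 | tert-butyl 5-O-{(E)-3-[3,4-bis(methoxymethoxy)phenyl]prop-2-enoyl}-4-O-(3-tert-butoxy-3-oxopropanoyl)-(−)-quinate | CC(C)(C)OC(=O)CC(=O)O[C@@H]1[C@H](O)C[C@@](O)(C(=O)OC(C)(C)C)C[C@H]1OC(=O)/C=C/c1ccc(OCOC)c(OCOC)c1 | intermediate
18 | 5-O-[(E)-caffeoyl]-4-O-malonyl-(−)-quinic acid | O=C(O)CC(=O)O[C@@H]1[C@H](O)C[C@@](O)(C(=O)O)C[C@H]1OC(=O)/C=C/c1ccc(O)c(O)c1 | target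

**Step count and risks**
Total steps: 11. Longest linear sequence: 10 steps (steps 1–8, 10, 11 from compound 1); step 9 is a one-step side branch.

Steps most likely to fail:

1. Step 5 (Proposed new method). What may go wrong: acetylene oligomerization or double insertion outrunning mono-insertion, β-siloxy elimination from the alkylnickel intermediate, or poor discrimination between the two enantiotopic ring bonds. Fallback with known chemistry, setting out from 5 and coming back at 7:
   - Enantioselective deprotonation of 5 with the chiral amide LiN[CH(Me)Ph]2 (the enantiomer that gives the 1R product) and Me3SiCl as internal quench (THF, −100 °C) is a known desymmetrization of 3-substituted cyclobutanones. It should give the silyl enol ether tert-butyl (1R)-1,3-bis[(trimethylsilyl)oxy]cyclobut-2-ene-1-carboxylate F1.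
   - Tf2NH-catalysed (or EtAlCl2-promoted) [2+2] cycloaddition of F1 with allyl propiolate and opening of the bicyclo[2.2.0]hexene is the known two-carbon ring expansion of cyclic silyl enol ethers, and it makes the same two ring bonds. It should give 1-allyl 4-tert-butyl (4R)-2,4-bis[(trimethylsilyl)oxy]cyclohexa-1,5-diene-1,4-dicarboxylate F2.
   - Pd(PPh3)4/morpholine deallylation–decarboxylation (zerovalent palladium, Tsuji–Trost type), then mild acidic hydrolysis of the dienol ether with conjugation of the alkene, should give 7. If the tertiary silyl ether is lost as well, the product is 8, which enters step 6 directly.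

2. Step 10. What may go wrong: competing acylation of the axial 3-OH, or base-induced migration of the malonyl group to O3 or O5. Fallback, setting out from 10 and coming back at 17:
   - 2,2-Dimethoxypropane/TsOH (cat.) in acetone closes the acetonide on the cis-3,4-diol to give tert-butyl 3,4-O-isopropylidene-(−)-quinate F5.
   - DIC/DMAP esterification with 16 at the only secondary hydroxyl gives tert-butyl 5-O-[(E)-3,4-bis(methoxymethoxy)cinnamoyl]-3,4-O-isopropylidene-(−)-quinate F6.
   - 80% aqueous AcOH at 40 °C removes the acetonide to give tert-butyl 5-O-[(E)-3,4-bis(methoxymethoxy)cinnamoyl]-(−)-quinate F7.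
   - Borinic-acid-catalysed acylation of its cis-diol at the equatorial O4 with acid chloride 12 gives 17. This detour also removes the O4/O5 discrimination asked of step 8.

3. Step 7. What may go wrong: poor facial selectivity of osmylation, because the free allylic hydroxyl can direct syn by hydrogen bonding and the axial C1 hydroxyl sits on the desired face. Fallback, setting out from 9 and coming back at 10:
   - Selective silylation of the secondary allylic hydroxyl (TBSCl, imidazole, DMF) gives tert-butyl (1S,5R)-5-[(tert-butyldimethylsilyl)oxy]-1-hydroxycyclohex-3-ene-1-carboxylate F3.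
   - OsO4/NMO dihydroxylation, now steered anti by the bulky, non-hydrogen-bonding silyl ether, gives tert-butyl 5-O-(tert-butyldimethylsilyl)-(−)-quinate F4.
   - HF·pyridine in THF removes the silyl group to give 10.

**Further compounds**
F1 | step 5 | tert-butyl (1R)-1,3-bis[(trimethylsilyl)oxy]cyclobut-2-ene-1-carboxylate | C[Si](C)(C)OC1=C[C@@](O[Si](C)(C)C)(C(=O)OC(C)(C)C)C1
F2 | step 5 | 1-allyl 4-tert-butyl (4R)-2,4-bis[(trimethylsilyl)oxy]cyclohexa-1,5-diene-1,4-dicarboxylate | C=CCOC(=O)C1=C(O[Si](C)(C)C)C[C@](O[Si](C)(C)C)(C(=O)OC(C)(C)C)C=C1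
F3 | step 7 | tert-butyl (1S,5R)-5-[(tert-butyldimethylsilyl)oxy]-1-hydroxycyclohex-3-ene-1-carboxylate | C1=CC[C@@](O)(C(=O)OC(C)(C)C)C[C@H]1O[Si](C)(C)C(C)(C)C
F4 | step 7 | tert-butyl 5-O-(tert-butyldimethylsilyl)-(−)-quinate | O[C@@H]1[C@H](O)C[C@@](O)(C(=O)OC(C)(C)C)C[C@H]1O[Si](C)(C)C(C)(C)C
F5 | step 10 | tert-butyl 3,4-O-isopropylidene-(−)-quinate | CC1(C)O[C@@H]2[C@H](O1)C[C@@](O)(C(=O)OC(C)(C)C)C[C@H]2O
F6 | step 10 | tert-butyl 5-O-[(E)-3,4-bis(methoxymethoxy)cinnamoyl]-3,4-O-isopropylidene-(−)-quinate | CC1(C)O[C@@H]2[C@H](O1)C[C@@](O)(C(=O)OC(C)(C)C)C[C@H]2OC(=O)/C=C/c1ccc(OCOC)c(OCOC)c1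
F7 | step 10 | tert-butyl 5-O-[(E)-3,4-bis(methoxymethoxy)cinnamoyl]-(−)-quinate | O[C@@H]1[C@H](O)C[C@@](O)(C(=O)OC(C)(C)C)C[C@H]1OC(=O)/C=C/c1ccc(OCOC)c(OCOC)c1
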